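**Retrosynthetic overview**
- Last bond made: the aryl ether O-3′–CH2 bond. The free triphenol core is joined to racemic 2-(oxiran-2-yl)propan-2-ol by a catalyst-controlled ring opening that also selects the (S)-carbinol.
- Triphenol core: from its tris-MOM ether, whose aldehyde comes from oxidation of a benzylic alcohol next to the diaryl ketone.
- Diaryl ketone C–C bond: ortho-lithiated bis-MOM 4-methylcatechol adds once to 4-(methoxymethoxy)-7-prenylphthalide.
- Phthalide: from methyl 2-bromo-5-hydroxybenzoate by MOM protection, directed magnesiation/formaldehyde trapping and Stille prenylation.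
- Rings: both benzene rings are bought intact. The only ring closed is the temporary lactone (step 2), which is reopened in the ketone-forming step (step 5).

Assumption: (salen)Co complexes are taken to recognise this epoxide with the same sense as other terminal epoxides, so the (S,S)-complex consumes and the (R,R)-complex leaves the (S)-enantiomer of 2-(oxiran-2-yl)propan-2-ol (its carbinol substituent ranks like CH2Cl in epichlorohydrin).

Abbreviations: MOM = methoxymethyl; TMP = 2,2,6,6-tetramethylpiperidin-1-yl; salen = N,N′-bis(3,5-di-tert-butylsalicylidene)cyclohexane-1,2-diamine dianion; ring A = the benzaldehyde ring; ring B = the 2,3-dioxygenated 5-methylbenzoyl ring (primed locants).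

**Step 1**
Reactants: 1 methyl 2-bromo-5-hydroxybenzoate; 2 chloromethyl methyl ether
Product: 3 methyl 2-bromo-5-(methoxymethoxy)benzoate
Conditions: i-Pr2NEt, CH2Cl2, 0 °C → rt
Reagents that add atoms: chloromethyl methyl ether (2), COCCl
Why: O-alkylation of the phenoxide (MOM protection, Williamson type); the ester and aryl bromide are inert, and the MOM ether later serves as a metal-directing group.

**Step 2**
Reactants: 3 methyl 2-bromo-5-(methoxymethoxy)benzoate; 4 paraformaldehyde
Product: 7 7-bromo-4-(methoxymethoxy)isobenzofuran-1(3H)-one, via arylmagnesium chloride 5 (not isolated), via benzylic alkoxide 6 (not isolated)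
Conditions: TMPMgCl·LiCl (1.3 equiv), THF, 0 → 25 °C; then (CH2O)n, 25 °C; aq NH4Cl
Reagents that add atoms: paraformaldehyde (4), C=O
Why: Knochel–Hauser directed ortho-magnesiation removes the only C–H ortho to the ester (flanked by CO2Me and OMOM) without touching Br or the ester; the aryl Grignard adds to formaldehyde and the alkoxide lactonises onto the neighbouring ester to give the phthalide.

**Step 3**
Reactants: 7 7-bromo-4-(methoxymethoxy)isobenzofuran-1(3H)-one; 8 tributyl(3-methylbut-2-en-1-yl)stannane
Product: 9 4-(methoxymethoxy)-7-(3-methylbut-2-en-1-yl)isobenzofuran-1(3H)-one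
Conditions: Pd(PPh3)4 (5 mol %), DMF, 100 °C
Reagents that add atoms: tributyl(3-methylbut-2-en-1-yl)stannane (8), CCCC[Sn](CCCC)(CCCC)CC=C(C)C
Why: Stille cross-coupling of the electron-poor aryl bromide; the η3-prenyl palladium aryl eliminates at the unsubstituted terminus to give the linear prenyl arene, and running it after step 2 keeps the benzylic/allylic CH2 away from the amide base.

**Step 4**
Reactants: 10 4-methylbenzene-1,2-diol; 2 chloromethyl methyl ether
Product: 11 1,2-bis(methoxymethoxy)-4-methylbenzene
Conditions: MOMCl (2.5 equiv), i-Pr2NEt, CH2Cl2, 0 °C → rt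
Reagents that add atoms: chloromethyl methyl ether (2), COCCl
Why: double MOM protection (Williamson-type O-alkylation) masks the catechol and installs the directing groups for ortho-lithiation.

**Step 5**
Reactants: 11 1,2-bis(methoxymethoxy)-4-methylbenzene; 9 4-(methoxymethoxy)-7-(3-methylbut-2-en-1-yl)isobenzofuran-1(3H)-one
Product: 14 [2,3-bis(methoxymethoxy)-5-methylphenyl][2-(hydroxymethyl)-3-(methoxymethoxy)-6-(3-methylbut-2-en-1-yl)phenyl]methanone, via aryllithium 12 (not isolated), via lithium lactolate 13 (not isolated)
Conditions: 11 (1.3 equiv), n-BuLi (1.2 equiv), TMEDA, THF, 0 °C; then 9, −78 → −40 °C; aq NH4Cl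
Reagents that add atoms: none
Why: directed ortho-lithiation of 11 at C-6 (ortho to OMOM, away from the methyl group) followed by acylation of the aryllithium by the lactone; the cyclic lithium lactolate is stable at low temperature and the ketone released on work-up is tri-ortho-substituted, so addition stops after one equivalent.

**Step 6**
Reactants: 14 [2,3-bis(methoxymethoxy)-5-methylphenyl][2-(hydroxymethyl)-3-(methoxymethoxy)-6-(3-methylbut-2-en-1-yl)phenyl]methanone
Product: 15 2-[2,3-bis(methoxymethoxy)-5-methylbenzoyl]-6-(methoxymethoxy)-3-(3-methylbut-2-en-1-yl)benzaldehyde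
Conditions: Dess–Martin periodinane, pyridine, CH2Cl2, 0 °C → rt
Reagents that add atoms: none
Why: Dess–Martin oxidation of the primary benzylic alcohol (open form of the hydroxy ketone/lactol pair) to the aldehyde; the pyridine buffer suppresses acid-induced isobenzofuran formation, and the alkene and MOM ethers are untouched.

**Step 7**
Reactants: 15 2-[2,3-bis(methoxymethoxy)-5-methylbenzoyl]-6-(methoxymethoxy)-3-(3-methylbut-2-en-1-yl)benzaldehyde
Product: 16 2-(2,3-dihydroxy-5-methylbenzoyl)-6-hydroxy-3-(3-methylbut-2-en-1-yl)benzaldehyde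
Conditions: 3 M aq HCl, THF, 45 °C
Reagents that add atoms: none
Why: acid-catalysed hydrolysis of the three aryl MOM acetals; dilute aqueous acid leaves the trisubstituted alkene, aldehyde and ketone intact, and the prenyl group is para (not ortho) to the ring A phenol so no chroman can form.

**Step 8**
Reactants: 17 2-methylbut-3-en-2-ol; 18 3-chloroperoxybenzoic acid
Product: 19 rac-2-(oxiran-2-yl)propan-2-ol
Conditions: mCPBA, CH2Cl2, 0 °C → rt
Reagents that add atoms: 3-chloroperoxybenzoic acid (18), OOC(=O)c1cccc(Cl)c1
Why: Prilezhaev epoxidation of the terminal alkene, assisted by hydrogen bonding to the allylic hydroxyl; the product is racemic and is resolved in step 9.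

**Step 9**
Reactants: 16 2-(2,3-dihydroxy-5-methylbenzoyl)-6-hydroxy-3-(3-methylbut-2-en-1-yl)benzaldehyde; 19 rac-2-(oxiran-2-yl)propan-2-ol
Product: 20 tenellone A, 2-(3-{[(2S)-2,3-dihydroxy-3-methylbutyl]oxy}-2-hydroxy-5-methylbenzoyl)-6-hydroxy-3-(3-methylbut-2-en-1-yl)benzaldehyde
Conditions: (S,S)-(salen)Co(OC(CF3)3) (10 mol %), rac-19 (4 equiv), 3 Å MS, TBME/CH2Cl2, 0 °C → rt, Ar
Reagents that add atoms: none
Why: Proposed new method: a site-selective phenolic kinetic resolution on an unprotected triphenol, in which a trivalent cobalt aryloxide (salen)Co–OAr formed from 16 delivers its oxygen to the CH2 terminus of the (S)-epoxide that a second (salen)Co unit activates as a Lewis acid (cooperative bimetallic ring opening; C-2 is not touched, so the (S)-carbinol of 20 is selected from the racemate and the (R)-epoxide is left); O-3′ is expected to react because the ring A 6-OH and the 2′-OH are locked in resonance-assisted O–H···O=C hydrogen bonds next to acyl groups (2′-O is flanked on both sides and cannot sit on the bulky cobalt centre) while 3′-OH is the only free, electron-rich phenol; the closest known reaction type is the (salen)Co-catalysed kinetic resolution of terminal epoxides with simple monophenols (and the related hydrolytic kinetic resolution), not yet shown for catechol-type polyphenols or for an epoxide bearing a free tertiary carbinol.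

**Compound list**
1 | methyl 2-bromo-5-hydroxybenzoate | COC(=O)c1cc(O)ccc1Br | starting material
2 | chloromethyl methyl ether (MOMCl) | COCCl | starting material
3 | methyl 2-bromo-5-(methoxymethoxy)benzoate | COC(=O)c1cc(OCOC)ccc1Br | intermediate
4 | paraformaldehyde (formaldehyde source) | C=O | starting material
5 | chloro[3-bromo-2-(methoxycarbonyl)-6-(methoxymethoxy)phenyl]magnesium | COC(=O)c1c(Br)ccc(OCOC)c1[Mg]Cl | intermediate
6 | chloromagnesium alkoxide of methyl 6-bromo-2-(hydroxymethyl)-3-(methoxymethoxy)benzoate | COC(=O)c1c(Br)ccc(OCOC)c1CO[Mg]Cl | intermediate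
7 | 7-bromo-4-(methoxymethoxy)isobenzofuran-1(3H)-one | O=C1OCc2c(OCOC)ccc(Br)c12 | intermediate
8 | tributyl(3-methylbut-2-en-1-yl)stannane | CCCC[Sn](CCCC)(CCCC)CC=C(C)C | starting material
9 | 4-(methoxymethoxy)-7-(3-methylbut-2-en-1-yl)isobenzofuran-1(3H)-one | O=C1OCc2c(OCOC)ccc(CC=C(C)C)c12 | intermediate
10 | 4-methylbenzene-1,2-diol (4-methylcatechol) | Cc1ccc(O)c(O)c1 | starting material
11 | 1,2-bis(methoxymethoxy)-4-methylbenzene | Cc1ccc(OCOC)c(OCOC)c1 | intermediate
12 | [2,3-bis(methoxymethoxy)-5-methylphenyl]lithium | [Li]c1cc(C)cc(OCOC)c1OCOC | intermediate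
13 | lithium 1-[2,3-bis(methoxymethoxy)-5-methylphenyl]-4-(methoxymethoxy)-7-(3-methylbut-2-en-1-yl)-1,3-dihydroisobenzofuran-1-olate | [Li]OC1(OCc2c(OCOC)ccc(CC=C(C)C)c12)c1cc(C)cc(OCOC)c1OCOC | intermediate
14 | [2,3-bis(methoxymethoxy)-5-methylphenyl][2-(hydroxymethyl)-3-(methoxymethoxy)-6-(3-methylbut-2-en-1-yl)phenyl]methanone | CC(C)=CCc1ccc(OCOC)c(CO)c1C(=O)c1cc(C)cc(OCOC)c1OCOC | intermediate
15 | 2-[2,3-bis(methoxymethoxy)-5-methylbenzoyl]-6-(methoxymethoxy)-3-(3-methylbut-2-en-1-yl)benzaldehyde | CC(C)=CCc1ccc(OCOC)c(C=O)c1C(=O)c1cc(C)cc(OCOC)c1OCOC | intermediate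
16 | 2-(2,3-dihydroxy-5-methylbenzoyl)-6-hydroxy-3-(3-methylbut-2-en-1-yl)benzaldehyde | CC(C)=CCc1ccc(O)c(C=O)c1C(=O)c1cc(C)cc(O)c1O | intermediate
17 | 2-methylbut-3-en-2-ol | CC(C)(O)C=C | starting material
18 | 3-chloroperoxybenzoic acid (mCPBA) | OOC(=O)c1cccc(Cl)c1 | starting material
19 | rac-2-(oxiran-2-yl)propan-2-ol | CC(C)(O)C1CO1 | intermediate
20 | tenellone A, 2-(3-{[(2S)-2,3-dihydroxy-3-methylbutyl]oxy}-2-hydroxy-5-methylbenzoyl)-6-hydroxy-3-(3-methylbut-2-en-1-yl)benzaldehyde | CC(C)=CCc1ccc(O)c(C=O)c1C(=O)c1cc(C)cc(OC[C@H](O)C(C)(C)O)c1O | target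

**Step count**
Total: 9 steps. Longest linear sequence: 7 steps (1 → 3 → 7 → 9 → 14 → 15 → 16 → 20, i.e. steps 1, 2, 3, 5, 6, 7, 9).

**Three steps most likely to fail**

Step 9 (the proposed new method). The main risks are:
- alkylation at O-2′ or at the ring A phenol, as is seen when 2,3-dihydroxyaryl carbonyl compounds are alkylated as mono-anions;
- oxidation of the catechol by the trivalent cobalt centre if air is admitted;
- loss of catalyst through chelation by the o-acylphenol units;
- a lower selectivity factor if the α-hydroxy epoxide binds cobalt through both oxygens.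

The fallback uses known chemistry, sets out from 16 and 19 and returns at 20. Racemic 19 is resolved by hydrolytic kinetic resolution [(R,R)-(salen)Co(OAc) 0.5 mol %, H2O 0.55 equiv, 0 °C → rt] and the unreacted 2-[(2S)-oxiran-2-yl]propan-2-ol F1 is distilled off. Triphenol 16 is converted into its trisodium salt (NaH 3.1 equiv, dry DMSO, rt). In this fully deprotonated form the non-chelated 3′-phenoxide is the most basic and most nucleophilic oxygen (the polyanion rule used for 3-O-alkylation of 2,3-dihydroxybenzaldehyde). It opens F1 at CH2 at 60 °C, and mild acidic work-up gives 20. Strictly anhydrous conditions are needed so that the 2-aroylbenzaldehyde does not undergo base-induced Cannizzaro/Tishchenko isomerisation.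

Step 5 (aryllithium plus hindered phthalide). Addition to the lactone carbonyl next to the prenyl-bearing carbon may be slow, and deprotonation of the lactone CH2 or a second addition may compete. The fallback sets out from 9 and returns at 15, so step 6 is not needed. Lactone 9 is reduced with i-Bu2AlH (CH2Cl2, −78 °C) to 4-(methoxymethoxy)-7-(3-methylbut-2-en-1-yl)-1,3-dihydroisobenzofuran-1-ol F2. Aryllithium 12 (2.3 equiv, THF, −78 → 0 °C) adds to its open hydroxy-aldehyde form to give [2,3-bis(methoxymethoxy)-5-methylphenyl][2-(hydroxymethyl)-3-(methoxymethoxy)-6-(3-methylbut-2-en-1-yl)phenyl]methanol F3. A double Swern oxidation [(COCl)2, DMSO, Et3N, CH2Cl2, −78 °C] then converts both carbinols at once into keto aldehyde 15.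

Step 2 (ester-directed magnesiation and formaldehyde trapping). The C–H between CO2Me and OMOM may be metalated incompletely, or the hindered aryl Grignard may be trapped poorly by paraformaldehyde. The fallback sets out from 3 and returns at 7. Ester 3 is saponified (LiOH, THF/H2O) to 2-bromo-5-(methoxymethoxy)benzoic acid F4. The free acid is lithiated between carboxylate and OMOM with LiTMP (2.2 equiv, THF, −78 °C) and formylated with DMF to give 7-bromo-3-hydroxy-4-(methoxymethoxy)isobenzofuran-1(3H)-one F5. Reduction with NaBH4 followed by acidification closes the lactone to 7.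

**Further compounds**
F1 | step 9 | 2-[(2S)-oxiran-2-yl]propan-2-ol | CC(C)(O)[C@@H]1CO1
F2 | step 5 | 4-(methoxymethoxy)-7-(3-methylbut-2-en-1-yl)-1,3-dihydroisobenzofuran-1-ol | OC1OCc2c(OCOC)ccc(CC=C(C)C)c12
F3 | step 5 | [2,3-bis(methoxymethoxy)-5-methylphenyl][2-(hydroxymethyl)-3-(methoxymethoxy)-6-(3-methylbut-2-en-1-yl)phenyl]methanol | CC(C)=CCc1ccc(OCOC)c(CO)c1C(O)c1cc(C)cc(OCOC)c1OCOC
F4 | step 2 | 2-bromo-5-(methoxymethoxy)benzoic acid | OC(=O)c1cc(OCOC)ccc1Br
F5 | step 2 | 7-bromo-3-hydroxy-4-(methoxymethoxy)isobenzofuran-1(3H)-one | OC1OC(=O)c2c(Br)ccc(OCOC)c12
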